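The numbers in the tables are calculated on assumed constants; noise was put on by code.

The pitfall is to carry the first-order decay of the midnight run into the new flask. In the midnight run the coupling partner stands at 0.22 M against 0.100 M of the two substrates together, but in the flask it stands at 0.220 M against 0.200 M, so in the flask it runs down with them, and the substrates together are the limiting reagent.

- midnight: left-handed substrate 0.050 M; right-handed substrate 0.050 M; coupling partner 0.22 M; free catalyst 0.10 mM; precatalyst 0.50 mM; run made earlier
- flask: left-handed substrate 0.10 M; coupling partner 0.220 M; free catalyst 0.10 mM; precatalyst 0.50 mM; right-handed substrate 0.10 M; time 10 h

midnight run (percent of the left-handed substrate and right-handed substrate together charged)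

| time / h | left-handed product / % | right-handed product / % |
|---|---|---|
| 0.250 | 2 | 4 |
| 0.500 | 8 | 1 |
| 1.33 | 12 | 6 |
| 3.00 | 21 | 14 |

(scatter of a reading: 2 percentage points)

- free catalyst is single-handed; left-handed substrate and right-handed substrate are mirror images of each other, charged as a racemate, each of them at the stated concentration
- steps that have been proposed: coupling partner + free catalyst + right-handed substrate -> free catalyst + right-handed product; free catalyst -> spent catalyst; left-handed product <-> right-handed product; coupling partner + free catalyst + left-handed substrate -> free catalyst + left-handed product; left-handed substrate + racemization catalyst <-> right-handed substrate + racemization catalyst; precatalyst <-> racemization catalyst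
- an excess is the difference of the two amounts in percent of their sum
- an excess is below zero if the other one leads

1. left-handed product and right-handed product together, in percent of the left-handed substrate and right-handed substrate charged together, at 10 h
2. excess of left-handed product over right-handed product in the product at 10 h
3. whether the exchange between left-handed substrate and right-handed substrate keeps pace with the reaction: how far the product's excess at 10 h gets from its value without exchange to its value with instant exchange (above 80 % keeps pace, below 20 % hardly takes part, else lags behind)

Follow one substrate molecule: at each moment it may be coupled, be flipped to its mirror image, or stay as it is. The midnight products at 3.00 h, put into a rate second order in c(substrates) and c(coupling partner), give 0.715 M⁻¹ h⁻¹, the coupling constant: coupling rate per c(substrates) and c(coupling partner) at 0.10 mM of free catalyst, proportional to free catalyst in the proposed steps.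

The ladder follows from it. The midnight readings stop at 3.00 h, earlier than the life of a substrate molecule at the charged c(coupling partner), 6.35 h. Next comes the life of the coupling partner at the charged c(substrates), 6.99 h. The asked 10 h lies beyond both, so the flask must be reckoned with both falling, and my integrated reckoning gives 62.9 %. The flip gets no clear rung: the last midnight excess reads 20.0 %, from readings good to 2 percentage points.

The forecast is lower than my reckoning, with 60 % (50 % to 68 %), and gives 21 % (11 % to 30 %) for the excess; for the exchange it says lags behind, holding that “the noise cannot exclude moderate racemization”.

The flask gives 60.6 % and an excess of 14.6 %, and its exchange keeps pace, at 86 % of the way.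

    coupling partner + free catalyst + right-handed substrate → free catalyst + right-handed product (k = 0.960 M⁻² s⁻¹)
    free catalyst → spent catalyst (k = 3.30 × 10⁻⁶ s⁻¹)
    left-handed product ⇌ right-handed product (k = 2.90 × 10⁻⁵ s⁻¹)
    coupling partner + free catalyst + left-handed substrate → free catalyst + left-handed product (k = 3.00 M⁻² s⁻¹)
    left-handed substrate + racemization catalyst ⇌ right-handed substrate + racemization catalyst, rate k5*[racemization catalyst]*[left-handed substrate] forward; the back reaction follows from the equilibrium constant (k = 1.50 M⁻¹ s⁻¹)
    precatalyst ⇌ racemization catalyst (K = 0.190, k = 1.00 × 10⁻⁴ s⁻¹)

In the flask the reckoned 62.9 % stands against 60.6 %, with free catalyst at 88.8 % at 10.0 h. The product excess in the flask falls from 44.1 % at 1.00 h to 14.6 % at 10.0 h, when left-handed and right-handed substrate stand at 18.9 % and 20.5 % of the two charged together. In the neighbour charged with 2.5 × 10⁻⁴ M of free catalyst, the coupling constant scaled to that charge gives 82.5 %, and that flask gives 80.5 %.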